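In a one-step world the target climbs once and stays, the gap to its plateau P∞ shrinking as exp(−t/τ), with τ the time for that gap to fall by a factor e.

| flask | substrate | reagent in the second phase | remark | time | volume of the second phase over the first |
|---|---|---|---|---|---|
| violet | 0.10 M | 0.055 M | run made earlier |  |  |
| teal | 0.10 M | 0.22 M | run made earlier |  |  |
| red | 0.20 M | 0.11 M | run made earlier |  |  |
| flask | 0.10 M | 0.110 M |  | 3.0 d | 0.25 |

| run | time / h | target / % |
|---|---|---|
| violet | 3.00 | 6.3 |
| violet | 8.00 | 9.9 |
| violet | 20.0 | 16.5 |
| violet | 40.0 | 15.0 |
| teal | 3.00 | 12.0 |
| teal | 8.00 | 26.2 |
| teal | 20.0 | 30.2 |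
| teal | 40.0 | 30.2 |
| red | 5.00 | 9.7 |
| red | 15.0 | 18.5 |
| red | 30.0 | 20.8 |
| red | 40.0 | 20.7 |

(scatter of a reading: 1 percentage point)

- in the second phase: reagent in the second phase; everything else is in the first
- charges count per volume of the first phase; a concentration in a rate is the amount of a species over the volume of its own phase; every rate counts per litre of the first phase
- the earlier runs hold the two phases in the same ratio of volumes as the flask asked about

- summer: doubling the transfer coefficient of the reagent in the second phase, all else as stated
- spring: doubling the amount of reagent in the second phase, all else as stated

- amount of target at 3.0 d, in percent of the substrate charged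
- the change that raises the amount of target at 3.0 d, in percent of the substrate charged most ("none" if none brings more than 2 percentage points) (summer / spring / none)
- amount of target at 3.0 d, in percent of the substrate charged, after spring

Red's readings give me τ = 6.81 h, so 3.0 d is 10.6 τ, and in this world I may read the flask off the last readings, those at 40.0 h.

I get there by two ways. From violet to teal, at equal substrate, the plateau rises as a power of the reagent charge, n = 0.505: this is the reagent exponent of the plateau, an apparent order. Carrying violet's reading to the flask's charge with n gives 21.3 %.

The second way takes red's 20.7 %, at the flask's reagent charge but twice its substrate. This is honest if the percent follows the reagent charge, not the reagent-to-substrate ratio. Violet and red share a ratio of 0.550, yet red reads higher by 5.7 percentage points, so the ratio is not what the percent follows. The two ways part by 0.60 points, less than the scatter of a reading, and I commit to their mean, 21.0 %.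

The forecast says 21.5 %, a little above mine, with spring as the best change and 30.2 % after it: “Spring is effectively the teal run”.

The flask gives 21.5 % at 3.0 d; spring adds 4.7 points, and summer changes it by −0.85 points. The equations are these:

    reagent in the reaction phase ⇌ reagent in the second phase, rate k1*([reagent in the reaction phase] - [reagent in the second phase]/K1) per volume of the first phase (partition coefficient = 0.320, kL = 6.30 × 10⁻⁴ min⁻¹)
    2 reagent in the reaction phase → homo dimer (k = 0.0280 M⁻¹ min⁻¹)
    substrate → decomposition product (k = 1.00 × 10⁻⁶ min⁻¹)
    reagent in the reaction phase + target → over-reacted product (k = 0.00190 M⁻¹ min⁻¹)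
    substrate + reagent in the reaction phase ⇌ target (K = 43.0 M⁻¹, k = 0.00960 M⁻¹ min⁻¹)

The flask's target is falling at that time, from 24.3 % after 1.50 d to 16.7 % after 6.00 d. Violet's reading carried by n stands 0.20 points from the flask's value. Carried on from 21.5 % through spring's doubling, n gives 30.5 %, and the spring flask holds 26.3 %.

(Readings and results are simulated for substances that don't exist, noise included.)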